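**Strategy.** The γ-lactone is disconnected at C8'–C9' and O–C9. C8' lies α to the C7' aryl ketone on ring B and β to the C9 ester, so a hydroxymethyl group on C8' places its oxygen γ to C9. In one operation formaldehyde adds to the ketone enolate and the new alkoxide closes the lactone, while C8' equilibrates trans to the C8 benzyl group of ring A. The precursor is a methyl (2R)-2-benzyl-4-aryl-4-oxobutanoate carrying both phenols as benzyl ethers and the ring C glycerol diol as an acetonide, made by auxiliary-controlled alkylation with a ring B bromoketone.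

Key step: step 11

**Labels.** Ring A = 4-hydroxy-3-methoxybenzyl arene on C7; C8 = lactone α-carbon; C9 = lactone carbonyl; C9' = lactone OCH2; C8' = lactone β-carbon; C7' = carbinol between C8' and ring B (central arene, C3' OMe, C4' ether oxygen); C8'' = ether CH, C9'' = its CH2OH, C7'' = benzylic carbinol on ring C.

**Remarks on the chemistry.**
- The target SMILES reads C8 R, C8' R (trans lactone), C7' R, C7'' S, C8'' S (threo glycerol unit).
- C8' is α to C7' and β (not γ) to C9; the γ position is the oxygen-bearing C9'.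
- The O7''/O9'' diol is carried as an isopropylidene acetal and released by mild acid while C7' is still a ketone. An arylmethylidene acetal would have to be hydrogenolysed at the end in competition with the benzylic C7''–O and C7'–O bonds. The last step therefore only cleaves two aryl benzyl ethers.
- The threo aryl ether is built by a glycolate aldol with the O–C8'' bond already in place, which avoids O-arylation of a hindered secondary alcohol.
- Felkin–Anh analysis of the trans ketone predicts the C7' S epimer from simple hydrides, so the (R)-carbinol is set by reagent control with the (R,R)-ligand.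
- Assumption: the chloroacetyl imide of step 1 is a catalogue compound in both enantiomeric forms (otherwise one N-acylation of (R)-4-benzyloxazolidin-2-one with chloroacetyl chloride). Formaldehyde is used as the commercial 37% aqueous solution.

**Route**

Step 1
Reactants: 1 4-hydroxy-3-methoxybenzonitrile; 2 (R)-4-benzyl-3-(chloroacetyl)oxazolidin-2-one
Product: 3 (R)-4-benzyl-3-[(4-cyano-2-methoxyphenoxy)acetyl]oxazolidin-2-one
Conditions: K2CO3, NaI (cat.), acetone, 45 °C
Reagents that add atoms: none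
Why: Williamson ether synthesis in which the weakly basic cyanophenoxide displaces the activated α-chloride (iodide-catalysed SN2) faster than it can attack the imide carbonyls; no stereocentre is formed.

Step 2
Reactants: 3 (R)-4-benzyl-3-[(4-cyano-2-methoxyphenoxy)acetyl]oxazolidin-2-one; 4 4-benzyloxy-3-methoxybenzaldehyde
Product: 6 (R)-4-benzyl-3-[(2R,3S)-3-(4-benzyloxy-3-methoxyphenyl)-2-(4-cyano-2-methoxyphenoxy)-3-hydroxypropanoyl]oxazolidin-2-one, via Z-boron enolate 5 (not isolated)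
Conditions: n-Bu2BOTf, i-Pr2NEt, CH2Cl2, −78 → 0 °C; then 4, −78 → 0 °C; then pH 7 buffer, MeOH, 30% H2O2, 0 °C
Reagents that add atoms: none
Why: Evans syn-glycolate aldol reaction, in which the Z-boron enolate reacts through a closed Zimmerman–Traxler chair on the face away from the auxiliary benzyl group, so the (R)-auxiliary should give the syn (2R,3S) adduct that becomes the threo C7'' S / C8'' S pair.

Step 3
Reactants: 6 (R)-4-benzyl-3-[(2R,3S)-3-(4-benzyloxy-3-methoxyphenyl)-2-(4-cyano-2-methoxyphenoxy)-3-hydroxypropanoyl]oxazolidin-2-one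
Product: 7 4-{[(1S,2S)-1-(4-benzyloxy-3-methoxyphenyl)-1,3-dihydroxypropan-2-yl]oxy}-3-methoxybenzonitrile
Conditions: NaBH4, THF/H2O (4:1), 0 °C → rt
Reagents that add atoms: none
Why: Reductive cleavage of the N-acyloxazolidinone reduces only the activated exocyclic imide carbonyl to the C9'' CH2OH, leaving the nitrile and both stereocentres untouched.

Step 4
Reactants: 7 4-{[(1S,2S)-1-(4-benzyloxy-3-methoxyphenyl)-1,3-dihydroxypropan-2-yl]oxy}-3-methoxybenzonitrile
Product: 8 4-{[(4S,5S)-4-(4-benzyloxy-3-methoxyphenyl)-2,2-dimethyl-1,3-dioxan-5-yl]oxy}-3-methoxybenzonitrile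
Conditions: Me2C(OMe)2, PPTS (cat.), acetone, rt
Reagents that add atoms: 2,2-dimethoxypropane COC(C)(C)OC
Why: Acid-catalysed transacetalisation of the 1,3-diol gives the six-membered isopropylidene acetal (cis-4-aryl-5-aryloxy-1,3-dioxane) without touching a stereocentre.

Step 5
Reactants: 8 4-{[(4S,5S)-4-(4-benzyloxy-3-methoxyphenyl)-2,2-dimethyl-1,3-dioxan-5-yl]oxy}-3-methoxybenzonitrile
Product: 10 1-(4-{[(4S,5S)-4-(4-benzyloxy-3-methoxyphenyl)-2,2-dimethyl-1,3-dioxan-5-yl]oxy}-3-methoxyphenyl)ethanone, via N-magnesio ketimine 9 (not isolated)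
Conditions: MeMgBr, THF, 55 °C; then aq. NH4Cl, aq. citric acid, 0 °C → rt
Reagents that add atoms: methylmagnesium bromide C[Mg]Br; water O
Why: Grignard addition to the aryl nitrile stops at the metallo-ketimine, which mildly acidic water hydrolyses much faster than the dioxane acetal, giving the methyl ketone that supplies C7' and C8'.

Step 6
Reactants: 10 1-(4-{[(4S,5S)-4-(4-benzyloxy-3-methoxyphenyl)-2,2-dimethyl-1,3-dioxan-5-yl]oxy}-3-methoxyphenyl)ethanone
Product: 12 2-bromo-1-(4-{[(4S,5S)-4-(4-benzyloxy-3-methoxyphenyl)-2,2-dimethyl-1,3-dioxan-5-yl]oxy}-3-methoxyphenyl)ethanone, via silyl enol ether 11 (not isolated)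
Conditions: LiN(SiMe3)2, Me3SiCl, THF, −78 °C; then NBS, THF, −78 → 0 °C
Reagents that add atoms: N-bromosuccinimide O=C1CCC(=O)N1Br
Why: α-Bromination through the silyl enol ether, which NBS brominates at low temperature far faster than the alkoxyarenes and without liberating acid that could open the acetonide.

Step 7
Reactants: 13 3-(4-hydroxy-3-methoxyphenyl)propanoic acid
Product: 14 3-(4-benzyloxy-3-methoxyphenyl)propanoic acid
Conditions: BnBr, NaOH, EtOH/H2O, 80 °C; then aq. HCl
Reagents that add atoms: benzyl bromide BrCc1ccccc1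
Why: Williamson benzylation of the phenoxide, which in aqueous ethanol is much more nucleophilic than the carboxylate, any benzyl ester being saponified in the same pot.

Step 8
Reactants: 14 3-(4-benzyloxy-3-methoxyphenyl)propanoic acid; 15 (S)-4-benzyloxazolidin-2-one
Product: 17 (S)-4-benzyl-3-[3-(4-benzyloxy-3-methoxyphenyl)propanoyl]oxazolidin-2-one, via mixed pivalic anhydride 16 (not isolated)
Conditions: t-BuCOCl, Et3N, THF, −20 °C; then 15, LiCl, −20 °C → rt
Reagents that add atoms: none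
Why: N-Acylation of the oxazolidinone through the pivaloyl mixed anhydride, which is attacked at its unhindered acyl carbon.

Step 9
Reactants: 17 (S)-4-benzyl-3-[3-(4-benzyloxy-3-methoxyphenyl)propanoyl]oxazolidin-2-one; 12 2-bromo-1-(4-{[(4S,5S)-4-(4-benzyloxy-3-methoxyphenyl)-2,2-dimethyl-1,3-dioxan-5-yl]oxy}-3-methoxyphenyl)ethanone
Product: 19 (S)-4-benzyl-3-[(2R)-2-(4-benzyloxy-3-methoxybenzyl)-4-(4-{[(4S,5S)-4-(4-benzyloxy-3-methoxyphenyl)-2,2-dimethyl-1,3-dioxan-5-yl]oxy}-3-methoxyphenyl)-4-oxobutanoyl]oxazolidin-2-one, via sodium Z-enolate 18 (not isolated)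
Conditions: NaN(SiMe3)2, THF, −78 °C; then 12, THF, −78 → −40 °C
Reagents that add atoms: none
Why: Evans asymmetric alkylation, in which the chelated sodium Z-enolate (used in slight excess) is alkylated by the highly SN2-reactive α-bromoketone on the face anti to the auxiliary benzyl group, which should set C8 as R and form the C8–C8' bond.

Step 10
Reactants: 19 (S)-4-benzyl-3-[(2R)-2-(4-benzyloxy-3-methoxybenzyl)-4-(4-{[(4S,5S)-4-(4-benzyloxy-3-methoxyphenyl)-2,2-dimethyl-1,3-dioxan-5-yl]oxy}-3-methoxyphenyl)-4-oxobutanoyl]oxazolidin-2-one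
Product: 20 methyl (2R)-2-(4-benzyloxy-3-methoxybenzyl)-4-(4-{[(4S,5S)-4-(4-benzyloxy-3-methoxyphenyl)-2,2-dimethyl-1,3-dioxan-5-yl]oxy}-3-methoxyphenyl)-4-oxobutanoate
Conditions: NaOMe, MeOH/THF, 0 °C; then aq. NH4Cl
Reagents that add atoms: methanol CO
Why: Methoxide transesterification at the exocyclic imide carbonyl at 0 °C should release the auxiliary without epimerising C8 or disturbing the ketone and the acetal.

Step 11
Reactants: 20 methyl (2R)-2-(4-benzyloxy-3-methoxybenzyl)-4-(4-{[(4S,5S)-4-(4-benzyloxy-3-methoxyphenyl)-2,2-dimethyl-1,3-dioxan-5-yl]oxy}-3-methoxyphenyl)-4-oxobutanoate; 21 formaldehyde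
Product: 23 (3R,4R)-3-(4-benzyloxy-3-methoxybenzyl)-4-(4-{[(4S,5S)-4-(4-benzyloxy-3-methoxyphenyl)-2,2-dimethyl-1,3-dioxan-5-yl]oxy}-3-methoxybenzoyl)dihydrofuran-2(3H)-one, via γ-hydroxy ester 22 (not isolated)
Conditions: 37% aq. HCHO, K2CO3 (0.5 equiv), THF/H2O, 0 °C → rt
Reagents that add atoms: none
Why: Carbonate reversibly deprotonates only the position α to the aryl ketone (C8', far more acidic than C8 beside the ester), the enolate adds to formaldehyde in a crossed aldol reaction (C8'–C9'), and the new primary alkoxide attacks the C9 methyl ester and expels methoxide (O–C9). The closest known reaction type is the base-mediated hydroxymethylation of 3-aroylpropanoic acids and esters with formalin, which gives 3-aroyl-γ-butyrolactones. The lactone closes in the 5-exo-trig mode by acyl substitution at C9. The one new stereocentre, C8', stays enolisable beside the ketone and is set under thermodynamic control by the fixed C8 centre, which places the aroyl group trans to the ring A benzyl group. The step needs reaction at C8' and not C8, a single hydroxymethylation and the trans ring; these are secured by the ketone/ester acidity gap, by fast lactonisation that removes the free hydroxymethyl group and leaves only a hindered tertiary enolate site, and by equilibration, while sub-stoichiometric carbonate and a short reaction time limit the reversible β-elimination of the C9 carboxylate.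

Step 12
Reactants: 23 (3R,4R)-3-(4-benzyloxy-3-methoxybenzyl)-4-(4-{[(4S,5S)-4-(4-benzyloxy-3-methoxyphenyl)-2,2-dimethyl-1,3-dioxan-5-yl]oxy}-3-methoxybenzoyl)dihydrofuran-2(3H)-one
Product: 24 (3R,4R)-3-(4-benzyloxy-3-methoxybenzyl)-4-(4-{[(1S,2S)-1-(4-benzyloxy-3-methoxyphenyl)-1,3-dihydroxypropan-2-yl]oxy}-3-methoxybenzoyl)dihydrofuran-2(3H)-one
Conditions: AcOH/THF/H2O (3:1:1), 40 °C
Reagents that add atoms: none
Why: Acid-catalysed acetal hydrolysis, which ionises at the isopropylidene carbon and is run while C7' is still a ketone, so no acid-labile carbinol beside ring B is present and the lactone, the benzyl ethers and the trans C8/C8' relationship should survive.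

Step 13
Reactants: 24 (3R,4R)-3-(4-benzyloxy-3-methoxybenzyl)-4-(4-{[(1S,2S)-1-(4-benzyloxy-3-methoxyphenyl)-1,3-dihydroxypropan-2-yl]oxy}-3-methoxybenzoyl)dihydrofuran-2(3H)-one
Product: 25 (3R,4R)-3-(4-benzyloxy-3-methoxybenzyl)-4-[(R)-(4-{[(1S,2S)-1-(4-benzyloxy-3-methoxyphenyl)-1,3-dihydroxypropan-2-yl]oxy}-3-methoxyphenyl)(hydroxy)methyl]dihydrofuran-2(3H)-one
Conditions: RuCl(p-cymene)[(R,R)-TsDPEN] (2 mol %), HCO2H/Et3N (5:2), EtOAc, 30 °C
Reagents that add atoms: none
Why: Noyori asymmetric transfer hydrogenation, in which the (R,R)-ligated ruthenium hydride recognises the ring B aryl group by a CH/π contact in its outer-sphere transition state and should deliver hydride to the face that gives the (R)-carbinol (the sense of (R)-1-arylethanols) against the Felkin–Anh bias of C8', while the acidic formate medium tolerates the free diol and should leave C8' and the lactone untouched.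

Step 14
Reactants: 25 (3R,4R)-3-(4-benzyloxy-3-methoxybenzyl)-4-[(R)-(4-{[(1S,2S)-1-(4-benzyloxy-3-methoxyphenyl)-1,3-dihydroxypropan-2-yl]oxy}-3-methoxyphenyl)(hydroxy)methyl]dihydrofuran-2(3H)-one
Product: 26 (3R,4R)-4-[(R)-(4-{[(1S,2S)-1,3-dihydroxy-1-(4-hydroxy-3-methoxyphenyl)propan-2-yl]oxy}-3-methoxyphenyl)(hydroxy)methyl]-3-(4-hydroxy-3-methoxybenzyl)dihydrofuran-2(3H)-one
Conditions: H2 (1 atm), 10% Pd/C, EtOAc/EtOH, rt, stopped after uptake of 2 equiv H2
Reagents that add atoms: none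
Why: Hydrogenolysis of the two aryl benzyl ethers over neutral Pd/C is much faster than cleavage of the benzylic C7'–OH and C7''–OH bonds, so brief exposure should free both phenols only.

**Compound list**

1 | 4-hydroxy-3-methoxybenzonitrile | N#Cc1ccc(O)c(OC)c1 | starting material
2 | (R)-4-benzyl-3-(chloroacetyl)oxazolidin-2-one | O=C(CCl)N1[C@H](Cc2ccccc2)COC1=O | starting material
3 | (R)-4-benzyl-3-[(4-cyano-2-methoxyphenoxy)acetyl]oxazolidin-2-one | N#Cc1ccc(OCC(=O)N2[C@H](Cc3ccccc3)COC2=O)c(OC)c1 | intermediate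
4 | 4-benzyloxy-3-methoxybenzaldehyde | COc1cc(C=O)ccc1OCc1ccccc1 | starting material
5 | Z-di-n-butylboron enolate of 3 | N#Cc1ccc(O/C=C(\OB(CCCC)CCCC)N2[C@H](Cc3ccccc3)COC2=O)c(OC)c1 | intermediate
6 | (R)-4-benzyl-3-[(2R,3S)-3-(4-benzyloxy-3-methoxyphenyl)-2-(4-cyano-2-methoxyphenoxy)-3-hydroxypropanoyl]oxazolidin-2-one | N#Cc1ccc(O[C@@H](C(=O)N2[C@H](Cc3ccccc3)COC2=O)[C@@H](O)c2ccc(OCc3ccccc3)c(OC)c2)c(OC)c1 | intermediate
7 | 4-{[(1S,2S)-1-(4-benzyloxy-3-methoxyphenyl)-1,3-dihydroxypropan-2-yl]oxy}-3-methoxybenzonitrile | N#Cc1ccc(O[C@@H](CO)[C@@H](O)c2ccc(OCc3ccccc3)c(OC)c2)c(OC)c1 | intermediate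
8 | 4-{[(4S,5S)-4-(4-benzyloxy-3-methoxyphenyl)-2,2-dimethyl-1,3-dioxan-5-yl]oxy}-3-methoxybenzonitrile | N#Cc1ccc(O[C@@H](COC2(C)C)[C@@H](O2)c2ccc(OCc3ccccc3)c(OC)c2)c(OC)c1 | intermediate
9 | N-bromomagnesio ketimine of 10 | CC(=N[Mg]Br)c1ccc(O[C@@H](COC2(C)C)[C@@H](O2)c2ccc(OCc3ccccc3)c(OC)c2)c(OC)c1 | intermediate
10 | 1-(4-{[(4S,5S)-4-(4-benzyloxy-3-methoxyphenyl)-2,2-dimethyl-1,3-dioxan-5-yl]oxy}-3-methoxyphenyl)ethanone | CC(=O)c1ccc(O[C@@H](COC2(C)C)[C@@H](O2)c2ccc(OCc3ccccc3)c(OC)c2)c(OC)c1 | intermediate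
11 | trimethylsilyl enol ether of 10 | C=C(O[Si](C)(C)C)c1ccc(O[C@@H](COC2(C)C)[C@@H](O2)c2ccc(OCc3ccccc3)c(OC)c2)c(OC)c1 | intermediate
12 | 2-bromo-1-(4-{[(4S,5S)-4-(4-benzyloxy-3-methoxyphenyl)-2,2-dimethyl-1,3-dioxan-5-yl]oxy}-3-methoxyphenyl)ethanone | BrCC(=O)c1ccc(O[C@@H](COC2(C)C)[C@@H](O2)c2ccc(OCc3ccccc3)c(OC)c2)c(OC)c1 | intermediate
13 | 3-(4-hydroxy-3-methoxyphenyl)propanoic acid | COc1cc(CCC(=O)O)ccc1O | starting material
14 | 3-(4-benzyloxy-3-methoxyphenyl)propanoic acid | COc1cc(CCC(=O)O)ccc1OCc1ccccc1 | intermediate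
15 | (S)-4-benzyloxazolidin-2-one | O=C1N[C@@H](Cc2ccccc2)CO1 | starting material
16 | mixed pivalic anhydride of 14 | COc1cc(CCC(=O)OC(=O)C(C)(C)C)ccc1OCc1ccccc1 | intermediate
17 | (S)-4-benzyl-3-[3-(4-benzyloxy-3-methoxyphenyl)propanoyl]oxazolidin-2-one | COc1cc(CCC(=O)N2[C@@H](Cc3ccccc3)COC2=O)ccc1OCc1ccccc1 | intermediate
18 | sodium Z-enolate of 17 | [Na+].[O-]/C(=C\Cc1ccc(OCc2ccccc2)c(OC)c1)N1[C@@H](Cc2ccccc2)COC1=O | intermediate
19 | (S)-4-benzyl-3-[(2R)-2-(4-benzyloxy-3-methoxybenzyl)-4-(4-{[(4S,5S)-4-(4-benzyloxy-3-methoxyphenyl)-2,2-dimethyl-1,3-dioxan-5-yl]oxy}-3-methoxyphenyl)-4-oxobutanoyl]oxazolidin-2-one | COc1cc(C[C@H](CC(=O)c2ccc(O[C@@H](COC3(C)C)[C@@H](O3)c3ccc(OCc4ccccc4)c(OC)c3)c(OC)c2)C(=O)N2[C@@H](Cc3ccccc3)COC2=O)ccc1OCc1ccccc1 | intermediate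
20 | methyl (2R)-2-(4-benzyloxy-3-methoxybenzyl)-4-(4-{[(4S,5S)-4-(4-benzyloxy-3-methoxyphenyl)-2,2-dimethyl-1,3-dioxan-5-yl]oxy}-3-methoxyphenyl)-4-oxobutanoate | COc1cc(C[C@H](CC(=O)c2ccc(O[C@@H](COC3(C)C)[C@@H](O3)c3ccc(OCc4ccccc4)c(OC)c3)c(OC)c2)C(=O)OC)ccc1OCc1ccccc1 | intermediate
21 | formaldehyde | C=O | starting material
22 | methyl (2R)-2-(4-benzyloxy-3-methoxybenzyl)-3-(hydroxymethyl)-4-(4-{[(4S,5S)-4-(4-benzyloxy-3-methoxyphenyl)-2,2-dimethyl-1,3-dioxan-5-yl]oxy}-3-methoxyphenyl)-4-oxobutanoate (both C3 epimers) | COc1cc(C[C@H](C(CO)C(=O)c2ccc(O[C@@H](COC3(C)C)[C@@H](O3)c3ccc(OCc4ccccc4)c(OC)c3)c(OC)c2)C(=O)OC)ccc1OCc1ccccc1 | intermediate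
23 | (3R,4R)-3-(4-benzyloxy-3-methoxybenzyl)-4-(4-{[(4S,5S)-4-(4-benzyloxy-3-methoxyphenyl)-2,2-dimethyl-1,3-dioxan-5-yl]oxy}-3-methoxybenzoyl)dihydrofuran-2(3H)-one | COc1cc(C[C@H]2C(=O)OC[C@@H]2C(=O)c2ccc(O[C@@H](COC3(C)C)[C@@H](O3)c3ccc(OCc4ccccc4)c(OC)c3)c(OC)c2)ccc1OCc1ccccc1 | intermediate
24 | (3R,4R)-3-(4-benzyloxy-3-methoxybenzyl)-4-(4-{[(1S,2S)-1-(4-benzyloxy-3-methoxyphenyl)-1,3-dihydroxypropan-2-yl]oxy}-3-methoxybenzoyl)dihydrofuran-2(3H)-one | COc1cc(C[C@H]2C(=O)OC[C@@H]2C(=O)c2ccc(O[C@@H](CO)[C@@H](O)c3ccc(OCc4ccccc4)c(OC)c3)c(OC)c2)ccc1OCc1ccccc1 | intermediate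
25 | (3R,4R)-3-(4-benzyloxy-3-methoxybenzyl)-4-[(R)-(4-{[(1S,2S)-1-(4-benzyloxy-3-methoxyphenyl)-1,3-dihydroxypropan-2-yl]oxy}-3-methoxyphenyl)(hydroxy)methyl]dihydrofuran-2(3H)-one | COc1cc(C[C@H]2C(=O)OC[C@@H]2[C@@H](O)c2ccc(O[C@@H](CO)[C@@H](O)c3ccc(OCc4ccccc4)c(OC)c3)c(OC)c2)ccc1OCc1ccccc1 | intermediate
26 | (3R,4R)-4-[(R)-(4-{[(1S,2S)-1,3-dihydroxy-1-(4-hydroxy-3-methoxyphenyl)propan-2-yl]oxy}-3-methoxyphenyl)(hydroxy)methyl]-3-(4-hydroxy-3-methoxybenzyl)dihydrofuran-2(3H)-one (CNP0233652.1) | COc1cc(C[C@H]2C(=O)OC[C@@H]2[C@@H](O)c2ccc(O[C@@H](CO)[C@@H](O)c3ccc(O)c(OC)c3)c(OC)c2)ccc1O | target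

**Step count and risks**

Total: 14 steps. Longest linear sequence: 12 steps (steps 1–6 and 9–14); the ring A branch (steps 7–8) joins at step 9.

Steps most likely to fail:

1. Step 11 (key step). What may go wrong: a second hydroxymethylation at C8'; base-induced β-elimination of the C9 carboxylate from the β-acyloxy ketone, followed by irreversible additions to the resulting enone; ester hydrolysis outrunning a slow aldol; slow erosion of C8 on long base exposure. Fallback (stepwise, through the carboxylate, so that no lactone is exposed to base): it sets out from 19 and returns at 23. Peroxide-assisted hydrolysis of the imide (LiOH, H2O2, THF/H2O, 0 °C) gives the keto acid (2R)-2-(4-benzyloxy-3-methoxybenzyl)-4-aryl-4-oxobutanoic acid F1. Hydroxymethylation of its sodium salt with formalin in dilute aqueous NaOH gives the γ-hydroxy acid (2R)-2-(4-benzyloxy-3-methoxybenzyl)-3-(hydroxymethyl)-4-aryl-4-oxobutanoic acid F2. Neutral carbodiimide lactonisation (EDC·HCl, DMAP cat., CH2Cl2) then closes the ring and lets C8' settle trans, giving 23.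

2. Step 13. What may go wrong: poor facial selectivity because the catalyst has to override the intrinsic Felkin–Anh bias of C8' (mismatched double stereodifferentiation); amine-promoted epimerisation at C8' or elimination during a slow reduction. Fallback (a different mode of reagent control in an aprotic, amine-free medium): oxazaborolidine-catalysed borane reduction with (S)-Me-CBS and excess BH3·SMe2 in THF at −20 °C, the extra borane capping the two hydroxyls as borates that methanol releases on work-up. It sets out from 24 and returns at 25 and makes no new compound (F0).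

3. Step 9. What may go wrong: proton transfer from the acidic α-bromoketone to the basic enolate, addition of the enolate to the ketone carbonyl, and a second alkylation through the more acidic product, all lowering conversion. Fallback (olefination then asymmetric hydrogenation in place of enolate alkylation): it sets out from 12, uses 4 as the aldehyde partner, and returns at 20. The sodium salt of trimethyl phosphonoacetate (NaH, THF, 0 °C) is alkylated by 12 to the phosphonate methyl 2-(dimethoxyphosphoryl)-4-aryl-4-oxobutanoate F3. Horner–Wadsworth–Emmons olefination with 4 (NaH, THF) gives the benzylidene keto ester methyl (E)-2-(4-benzyloxy-3-methoxybenzylidene)-4-aryl-4-oxobutanoate F4. Asymmetric hydrogenation of the trisubstituted acrylate C=C with a cationic iridium phosphinooxazoline complex, [Ir(cod)(PHOX)]B[3,5-(CF3)2C6H3]4, under H2 in CH2Cl2 sets C8 and gives 20; the ligand antipode is chosen to deliver C8 R, and ketone, benzyl ethers and acetal should be spared.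

**Further compounds**

F1 | step 11 | (2R)-2-(4-benzyloxy-3-methoxybenzyl)-4-(4-{[(4S,5S)-4-(4-benzyloxy-3-methoxyphenyl)-2,2-dimethyl-1,3-dioxan-5-yl]oxy}-3-methoxyphenyl)-4-oxobutanoic acid | COc1cc(C[C@H](CC(=O)c2ccc(O[C@@H](COC3(C)C)[C@@H](O3)c3ccc(OCc4ccccc4)c(OC)c3)c(OC)c2)C(=O)O)ccc1OCc1ccccc1
F2 | step 11 | (2R)-2-(4-benzyloxy-3-methoxybenzyl)-3-(hydroxymethyl)-4-(4-{[(4S,5S)-4-(4-benzyloxy-3-methoxyphenyl)-2,2-dimethyl-1,3-dioxan-5-yl]oxy}-3-methoxyphenyl)-4-oxobutanoic acid (both C3 epimers) | COc1cc(C[C@H](C(CO)C(=O)c2ccc(O[C@@H](COC3(C)C)[C@@H](O3)c3ccc(OCc4ccccc4)c(OC)c3)c(OC)c2)C(=O)O)ccc1OCc1ccccc1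
F0 | step 13 | none | none
F3 | step 9 | methyl 2-(dimethoxyphosphoryl)-4-(4-{[(4S,5S)-4-(4-benzyloxy-3-methoxyphenyl)-2,2-dimethyl-1,3-dioxan-5-yl]oxy}-3-methoxyphenyl)-4-oxobutanoate | COC(=O)C(CC(=O)c1ccc(O[C@@H](COC2(C)C)[C@@H](O2)c2ccc(OCc3ccccc3)c(OC)c2)c(OC)c1)P(=O)(OC)OC
F4 | step 9 | methyl (E)-2-(4-benzyloxy-3-methoxybenzylidene)-4-(4-{[(4S,5S)-4-(4-benzyloxy-3-methoxyphenyl)-2,2-dimethyl-1,3-dioxan-5-yl]oxy}-3-methoxyphenyl)-4-oxobutanoate | COc1cc(/C=C(\CC(=O)c2ccc(O[C@@H](COC3(C)C)[C@@H](O3)c3ccc(OCc4ccccc4)c(OC)c3)c(OC)c2)C(=O)OC)ccc1OCc1ccccc1
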